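**Plan**

1. Cuts: the interflavan bond C4(upper)–C6(lower); in each half the C3–O bond and the C2–aryl bond, back to one achiral chromone; then the C2–C3 link of that chromone, where C3 is taken out to leave a benzofuran-3(2H)-one with ring A complete.
2. Forward order: ring A is bought as 6,7-dihydroxybenzofuran-3(2H)-one; its five-membered furanone ring is enlarged by one carbon to the pyranone (ring C); ring B is added by conjugate arylation; C3 is oxygenated and C4 reduced; the upper 3,4-diol is ionised at C4 and joined to C6 of the lower half; deprotection ends the route.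
3. Enabling feature: the C3 ketone of the furanone ring, enolised toward C2, gives an aromatic 3-silyloxybenzofuran whose C2=C3 bond carries a donor at each end (ring oxygen O1 on C2, O–Si on C3). It takes up a carbene, and the cyclopropane bond C2–C3 shared by the three- and five-membered rings then opens between two oxygen-stabilised termini.
4. Stereochemistry: C2 of each half from ligand-controlled Pd-catalysed conjugate addition (opposite ligand antipodes); C3 from oxidation of the enol ether anti to the 2-aryl group; lower C4 from NaBH4 reduction of the trans-dihydroflavonol; upper C4 from attack of the lower arene anti to the 3-hydroxyl of the flavan-4-yl cation.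
5. The carbonyl oxygen of the starting furanone is kept throughout: it ends as the 4-hydroxyl of the lower unit and serves as the leaving group of the upper unit.

Key step: step 3

Remark: which antipode of the t-BuPyOX ligand gives the (2S)-flavanone 9 is assumed to be settled by a trial run; step 9 uses the other antipode.

**Route**

Step 1
Reactants: 1 6,7-dihydroxy-1-benzofuran-3(2H)-one
Product: 2 6,7-bis(benzyloxy)-1-benzofuran-3(2H)-one
Conditions: BnBr (2.2 equiv), K2CO3, DMF, 50 °C
Reagents that add atoms: benzyl bromide BrCc1ccccc1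
Why: Williamson ether synthesis: K2CO3 deprotonates only the two phenols (far more acidic than the C2 methylene), so both are O-benzylated and ring A is protected for the whole route.

Step 2
Reactants: 2 6,7-bis(benzyloxy)-1-benzofuran-3(2H)-one
Product: 3 6,7-bis(benzyloxy)-3-[(tert-butyldimethylsilyl)oxy]-1-benzofuran
Conditions: TBSOTf, Et3N, CH2Cl2, 0 °C
Reagents that add atoms: tert-butyldimethylsilyl triflate CC(C)(C)[Si](C)(C)OS(=O)(=O)C(F)(F)F
Why: Soft enolisation and O-silylation give the silyl enol ether, which is an aromatic benzofuran and should therefore form readily; it places the activating silyloxy group on C3 for the carbene step.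

Step 3
Reactants: 3 6,7-bis(benzyloxy)-3-[(tert-butyldimethylsilyl)oxy]-1-benzofuran
Product: 6 7,8-bis(benzyloxy)-3-bromo-4H-chromen-4-one, via dibromocyclopropane adduct 4 (not isolated), via 3-bromo-4-silyloxychromenylium bromide 5 (not isolated)
Conditions: CHBr3, KOt-Bu, hexane–THF, −20 → 20 °C
Reagents that add atoms: bromoform BrC(Br)Br
Why: Dibromocarbene, formed by α-elimination from bromoform, should add in a [2+1] cheletropic step to the C2=C3 bond of the furan ring, the most electron-rich π bond of 3 because it is flanked by the ring oxygen O1 and the silyloxy group, and thereby dearomatise the furan ring to the cis-fused cyclopropane 4. Release of cyclopropane strain then drives ionisation of the endo C–Br bond with disrotatory electrocyclic opening of the C2–C3 bond shared by the three- and five-membered rings, pushed by the oxygen lone pairs at both termini, so that the carbene carbon is inserted as C3 and the five-membered ring becomes the six-membered chromenylium ion 5; bromide then removes the silyl group and leaves the pyranone carbonyl of 6. The closest known reaction type is the one-carbon ring expansion of cyclic silyl enol ethers to 2-halo-enones with dihalocarbenes, the oxygen counterpart of the Ciamician–Dennstedt rearrangement. The only ring closed is the cyclopropane, by [2+1] cycloaddition; the six-membered ring arises from it by electrocyclic ring opening and not by a cyclisation. No stereocentre survives the step, since C2, C3 and C4 of 6 are trigonal. The step needs chemoselectivity for the furan double bond over the benzenoid rings and regioselective cleavage of the internal cyclopropane bond: the first is secured by the two oxygen donors on that bond, the second by the ring fusion, which lets only the endo bromide leave and only the shared bond open.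

Step 4
Reactants: 6 7,8-bis(benzyloxy)-3-bromo-4H-chromen-4-one
Product: 7 7,8-bis(benzyloxy)-4H-chromen-4-one
Conditions: Bu3SnH, AIBN (cat.), toluene, 80 °C
Reagents that add atoms: none
Why: Radical chain hydrodehalogenation: the stannyl radical abstracts the vinylic bromine and the vinyl radical takes hydrogen from Bu3SnH, which removes the helper bromine while the benzyl ethers and the pyranone stay untouched.

Step 5
Reactants: 7 7,8-bis(benzyloxy)-4H-chromen-4-one; 8 [4-(benzyloxy)phenyl]boronic acid
Product: 9 (2S)-7,8-bis(benzyloxy)-2-[4-(benzyloxy)phenyl]chroman-4-one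
Conditions: Pd(OCOCF3)2 (5 mol %), t-BuPyOX (one antipode, 6 mol %), NH4PF6, H2O, ClCH2CH2Cl, 60 °C
Reagents that add atoms: none
Why: Pd-catalysed asymmetric conjugate addition of an arylboronic acid to a chromone: transmetalation gives an aryl–Pd species whose chiral pyridine–oxazoline ligand directs migratory insertion of the C2=C3 bond to one face, which sets C2, and protonolysis of the palladium enolate releases the flavanone.

Step 6
Reactants: 9 (2S)-7,8-bis(benzyloxy)-2-[4-(benzyloxy)phenyl]chroman-4-one
Product: 12 (2R,3R)-7,8-bis(benzyloxy)-2-[4-(benzyloxy)phenyl]-3-hydroxychroman-4-one, via trimethylsilyl enol ether 10 (not isolated), via silyloxy epoxide 11 (not isolated)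
Conditions: LiN(SiMe3)2, Me3SiCl, THF, −78 °C; then DMDO, acetone–CH2Cl2, −78 → −20 °C; aq. citric acid work-up
Reagents that add atoms: dimethyldioxirane CC1(C)OO1
Why: Rubottom oxidation: the kinetic lithium enolate is trapped at once as the silyl enol ether so that ring C does not open, and DMDO should epoxidise C3=C4 on the face opposite to the 2-aryl group, so that hydrolysis of the silyloxy epoxide leaves the 3-hydroxyl trans to the aryl group.

Step 7
Reactants: 12 (2R,3R)-7,8-bis(benzyloxy)-2-[4-(benzyloxy)phenyl]-3-hydroxychroman-4-one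
Product: 13 (2R,3S,4R)-7,8-bis(benzyloxy)-2-[4-(benzyloxy)phenyl]chroman-3,4-diol
Conditions: NaBH4, MeOH–THF, −20 °C
Reagents that add atoms: none
Why: Diastereoselective carbonyl reduction under substrate control: hydride should add to C4 of the 2,3-trans-dihydroflavonol from the pseudo-axial side and leave the equatorial 4-hydroxyl trans to the 3-hydroxyl, the usual outcome for NaBH4 in this class.

Step 8
Reactants: 13 (2R,3S,4R)-7,8-bis(benzyloxy)-2-[4-(benzyloxy)phenyl]chroman-3,4-diol
Product: 14 3,4-bis-O-(tert-butyldimethylsilyl) ether of 13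
Conditions: TBSOTf (3 equiv), 2,6-lutidine, CH2Cl2, 0 °C
Reagents that add atoms: tert-butyldimethylsilyl triflate CC(C)(C)[Si](C)(C)OS(=O)(=O)C(F)(F)F
Why: Silyl ether formation on both secondary hydroxyls keeps them from O-alkylation and keeps the benzylic C4–O bond from ionising in step 12, and the bulky 4-silyloxy group screens C5.

Step 9
Reactants: 7 7,8-bis(benzyloxy)-4H-chromen-4-one; 8 [4-(benzyloxy)phenyl]boronic acid
Product: 15 (2R)-7,8-bis(benzyloxy)-2-[4-(benzyloxy)phenyl]chroman-4-one
Conditions: Pd(OCOCF3)2 (5 mol %), t-BuPyOX (other antipode, 6 mol %), NH4PF6, H2O, ClCH2CH2Cl, 60 °C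
Reagents that add atoms: none
Why: The same Pd-catalysed asymmetric conjugate addition as in step 5; the enantiomeric ligand should deliver the aryl group to the opposite face and set the (2R) centre.

Step 10
Reactants: 15 (2R)-7,8-bis(benzyloxy)-2-[4-(benzyloxy)phenyl]chroman-4-one
Product: 18 (2S,3S)-7,8-bis(benzyloxy)-2-[4-(benzyloxy)phenyl]-3-hydroxychroman-4-one, via trimethylsilyl enol ether 16 (not isolated), via silyloxy epoxide 17 (not isolated)
Conditions: LiN(SiMe3)2, Me3SiCl, THF, −78 °C; then DMDO, acetone–CH2Cl2, −78 → −20 °C; aq. citric acid work-up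
Reagents that add atoms: dimethyldioxirane CC1(C)OO1
Why: Rubottom oxidation as in step 6; epoxidation anti to the 2-aryl group should give the 2,3-trans hydroxy ketone of the enantiomeric series.

Step 11
Reactants: 18 (2S,3S)-7,8-bis(benzyloxy)-2-[4-(benzyloxy)phenyl]-3-hydroxychroman-4-one
Product: 19 (2S,3R,4S)-7,8-bis(benzyloxy)-2-[4-(benzyloxy)phenyl]chroman-3,4-diol
Conditions: NaBH4, MeOH–THF, −20 °C
Reagents that add atoms: none
Why: Carbonyl reduction as in step 7; the configuration formed at C4 is not critical here because this centre is ionised in step 12.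

Step 12
Reactants: 19 (2S,3R,4S)-7,8-bis(benzyloxy)-2-[4-(benzyloxy)phenyl]chroman-3,4-diol; 14 3,4-bis-O-(tert-butyldimethylsilyl) ether of 13
Product: 20 hexa-O-benzyl-3,4-bis-O-(tert-butyldimethylsilyl) derivative of the target
Conditions: 14 (3 equiv), BF3·OEt2 (0.3 equiv), 4 Å molecular sieves, CH2Cl2, −78 → −30 °C; Et3N quench
Reagents that add atoms: none
Why: Friedel–Crafts alkylation through a flavan-4-yl cation: BF3 should ionise the free benzylic 4-hydroxyl of 19 (the silylated one of 14 is less basic and hindered), C6 of 14 is the only ring-A position activated by two conjugated oxygens (para to O1, ortho to the 7-benzyloxy group, whereas C5 faces the twisted 8-benzyloxy group and the 4-silyloxy group), and the arene should add anti to the 3-hydroxyl of the half-chair cation, which sets the upper C4 with the 3,4-trans relation.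

Step 13
Reactants: 20 hexa-O-benzyl-3,4-bis-O-(tert-butyldimethylsilyl) derivative of the target
Product: 21 3,4-bis-O-(tert-butyldimethylsilyl) ether (lower unit) of the target
Conditions: H2 (1 atm), Pd(OH)2/C, EtOAc–THF, 20 °C
Reagents that add atoms: none
Why: Hydrogenolysis of the six aryl benzyl ethers; the silyl groups protect the benzylic C4–O bond of the lower unit, which as a free 4-hydroxyl para to a phenol would be at risk of hydrogenolysis.

Step 14
Reactants: 21 3,4-bis-O-(tert-butyldimethylsilyl) ether (lower unit) of the target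
Product: 22 target
Conditions: Et3N·3HF, THF–MeCN, 20 → 40 °C, argon
Reagents that add atoms: none
Why: Fluoride-mediated desilylation under nearly neutral conditions should free the 3,4-diol without ionising the acid-labile benzylic 4-hydroxyl or oxidising the pyrogallol-type rings.

**Compound list**

1 | 6,7-dihydroxy-1-benzofuran-3(2H)-one | O=C1COc2c1ccc(O)c2O | starting material
2 | 6,7-bis(benzyloxy)-1-benzofuran-3(2H)-one | O=C1COc2c1ccc(OCc1ccccc1)c2OCc1ccccc1 | intermediate
3 | 6,7-bis(benzyloxy)-3-[(tert-butyldimethylsilyl)oxy]-1-benzofuran | CC(C)(C)[Si](C)(C)Oc1coc2c1ccc(OCc1ccccc1)c2OCc1ccccc1 | intermediate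
4 | 3,4-bis(benzyloxy)-1,1-dibromo-6b-[(tert-butyldimethylsilyl)oxy]-1a,6b-dihydro-1H-cyclopropa[b][1]benzofuran (racemic, cis-fused) | CC(C)(C)[Si](C)(C)OC12C(Br)(Br)C1Oc1c2ccc(OCc2ccccc2)c1OCc1ccccc1 | intermediate
5 | 7,8-bis(benzyloxy)-3-bromo-4-[(tert-butyldimethylsilyl)oxy]chromenylium bromide | CC(C)(C)[Si](C)(C)Oc1c(Br)c[o+]c2c1ccc(OCc1ccccc1)c2OCc1ccccc1.[Br-] | intermediate
6 | 7,8-bis(benzyloxy)-3-bromo-4H-chromen-4-one | O=c1c(Br)coc2c1ccc(OCc1ccccc1)c2OCc1ccccc1 | intermediate
7 | 7,8-bis(benzyloxy)-4H-chromen-4-one | O=c1ccoc2c1ccc(OCc1ccccc1)c2OCc1ccccc1 | intermediate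
8 | [4-(benzyloxy)phenyl]boronic acid | OB(O)c1ccc(OCc2ccccc2)cc1 | starting material
9 | (2S)-7,8-bis(benzyloxy)-2-[4-(benzyloxy)phenyl]chroman-4-one | c1ccc(cc1)COc1ccc(cc1)[C@H]1Oc2c(ccc(OCc3ccccc3)c2OCc2ccccc2)C(=O)C1 | intermediate
10 | (2S)-7,8-bis(benzyloxy)-2-[4-(benzyloxy)phenyl]-4-(trimethylsilyloxy)-2H-chromene | c1ccc(cc1)COc1ccc(cc1)[C@H]1Oc2c(ccc(OCc3ccccc3)c2OCc2ccccc2)C(O[Si](C)(C)C)=C1 | intermediate
11 | (2R)-7,8-bis(benzyloxy)-2-[4-(benzyloxy)phenyl]-3,4-epoxy-4-(trimethylsilyloxy)chroman, oxirane trans to the 2-aryl group | c1ccc(cc1)COc1ccc(cc1)[C@H]1Oc2c(ccc(OCc3ccccc3)c2OCc2ccccc2)[C@]2(O[Si](C)(C)C)O[C@H]12 | intermediate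
12 | (2R,3R)-7,8-bis(benzyloxy)-2-[4-(benzyloxy)phenyl]-3-hydroxychroman-4-one | c1ccc(cc1)COc1ccc(cc1)[C@H]1Oc2c(ccc(OCc3ccccc3)c2OCc2ccccc2)C(=O)[C@@H]1O | intermediate
13 | (2R,3S,4R)-7,8-bis(benzyloxy)-2-[4-(benzyloxy)phenyl]chroman-3,4-diol (2,3-trans-3,4-trans) | c1ccc(cc1)COc1ccc(cc1)[C@H]1Oc2c(ccc(OCc3ccccc3)c2OCc2ccccc2)[C@@H](O)[C@@H]1O | intermediate
14 | 3,4-bis-O-(tert-butyldimethylsilyl) ether of 13 (2R; 2,3-trans-3,4-trans) | c1ccc(cc1)COc1ccc(cc1)[C@H]1Oc2c(ccc(OCc3ccccc3)c2OCc2ccccc2)[C@@H](O[Si](C)(C)C(C)(C)C)[C@@H]1O[Si](C)(C)C(C)(C)C | intermediate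
15 | (2R)-7,8-bis(benzyloxy)-2-[4-(benzyloxy)phenyl]chroman-4-one | c1ccc(cc1)COc1ccc(cc1)[C@@H]1Oc2c(ccc(OCc3ccccc3)c2OCc2ccccc2)C(=O)C1 | intermediate
16 | (2R)-7,8-bis(benzyloxy)-2-[4-(benzyloxy)phenyl]-4-(trimethylsilyloxy)-2H-chromene | c1ccc(cc1)COc1ccc(cc1)[C@@H]1Oc2c(ccc(OCc3ccccc3)c2OCc2ccccc2)C(O[Si](C)(C)C)=C1 | intermediate
17 | (2S)-7,8-bis(benzyloxy)-2-[4-(benzyloxy)phenyl]-3,4-epoxy-4-(trimethylsilyloxy)chroman, oxirane trans to the 2-aryl group | c1ccc(cc1)COc1ccc(cc1)[C@@H]1Oc2c(ccc(OCc3ccccc3)c2OCc2ccccc2)[C@@]2(O[Si](C)(C)C)O[C@@H]12 | intermediate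
18 | (2S,3S)-7,8-bis(benzyloxy)-2-[4-(benzyloxy)phenyl]-3-hydroxychroman-4-one | c1ccc(cc1)COc1ccc(cc1)[C@@H]1Oc2c(ccc(OCc3ccccc3)c2OCc2ccccc2)C(=O)[C@H]1O | intermediate
19 | (2S,3R,4S)-7,8-bis(benzyloxy)-2-[4-(benzyloxy)phenyl]chroman-3,4-diol (2,3-trans-3,4-trans) | c1ccc(cc1)COc1ccc(cc1)[C@@H]1Oc2c(ccc(OCc3ccccc3)c2OCc2ccccc2)[C@H](O)[C@H]1O | intermediate
20 | hexa-O-benzyl-3,4-bis-O-(tert-butyldimethylsilyl) derivative of the target: upper unit (2S), 3-OH trans to the 2-aryl group, C4–C6 bond trans to 3-OH; lower unit as in 14 | C(c1ccccc1)Oc1ccc([C@H]2Oc3c(cc([C@H]4c5ccc(OCc6ccccc6)c(OCc6ccccc6)c5O[C@@H](c5ccc(OCc6ccccc6)cc5)[C@@H]4O)c(OCc4ccccc4)c3OCc3ccccc3)[C@@H](O[Si](C)(C)C(C)(C)C)[C@@H]2O[Si](C)(C)C(C)(C)C)cc1 | intermediate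
21 | 3,4-bis-O-(tert-butyldimethylsilyl) ether (lower unit) of the target, all phenols free | Oc1ccc([C@H]2Oc3c(cc([C@H]4c5ccc(O)c(O)c5O[C@@H](c5ccc(O)cc5)[C@@H]4O)c(O)c3O)[C@@H](O[Si](C)(C)C(C)(C)C)[C@@H]2O[Si](C)(C)C(C)(C)C)cc1 | intermediate
22 | (2R,3S,4R)-2-(4-hydroxyphenyl)-6-[(2S,3R,4S)-3,7,8-trihydroxy-2-(4-hydroxyphenyl)chroman-4-yl]chroman-3,4,7,8-tetrol | Oc1ccc([C@H]2Oc3c(cc([C@H]4c5ccc(O)c(O)c5O[C@@H](c5ccc(O)cc5)[C@@H]4O)c(O)c3O)[C@@H](O)[C@@H]2O)cc1 | target

**Count**

Total steps: 14. Longest linear sequence: 11 steps (steps 1 to 8, then 12 to 14).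

**Steps most likely to fail, with fallbacks**

Step 12 (interflavan coupling). What may go wrong is competing ionisation of the silylated C4–O bond of 14, self-condensation of the cation from 19 through its own ring A, or sluggish attack by the only moderately nucleophilic 1,2,3-trioxygenated ring. The fallback replaces Lewis-acid activation by thiophilic activation of an isolable thioether. Setting out from 19, benzyl mercaptan in acetic acid would give (2S,3S)-7,8-bis(benzyloxy)-2-[4-(benzyloxy)phenyl]-4-(benzylsulfanyl)chroman-3-ol F1 (3,4-trans isomer drawn; the C4 epimer serves equally). AgBF4 in THF at 0 °C, buffered with a hindered pyridine and in the presence of 14, would then release the cation from the C–S bond only, and the sequence comes back to the route at 20.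

Step 3 (ring expansion). What may go wrong is loss of the silyl group from 3 to tert-butoxide before the carbene adds, or slow carbene addition to the aromatic furan π bond. The fallback keeps the ring expansion but opens the shared bond through a radical instead of a cation. Setting out from 3, Et2Zn and CH2I2 would give the siloxycyclopropane 3,4-bis(benzyloxy)-6b-[(tert-butyldimethylsilyl)oxy]-1a,6b-dihydro-1H-cyclopropa[b][1]benzofuran F2. FeCl3 in DMF at 0 °C would oxidise it to the alkoxy radical, whose β-scission of the shared C–C bond and chlorine transfer would give 7,8-bis(benzyloxy)-2-chlorochroman-4-one F3. NaOAc in MeOH would eliminate HCl and come back to the route at 7, so that step 4 is no longer needed.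

Step 6 (Rubottom oxidation). What may go wrong is opening of ring C from the enolate, with loss of the C2 configuration, or over-oxidation to the flavonol. The fallback brings in the 3-oxygen through an alkene instead of an enolate. Setting out from 9, NaBH4 would give (2S,4S)-7,8-bis(benzyloxy)-2-[4-(benzyloxy)phenyl]chroman-4-ol F4. Acid-catalysed dehydration (TsOH, toluene) would give (2S)-7,8-bis(benzyloxy)-2-[4-(benzyloxy)phenyl]-2H-chromene F5. Dihydroxylation with OsO4 and N-methylmorpholine N-oxide anti to the aryl group would give (2R,3S,4S)-7,8-bis(benzyloxy)-2-[4-(benzyloxy)phenyl]chroman-3,4-diol F6. Activated MnO2 would oxidise only the benzylic C4 carbinol and come back to the route at 12.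

**Further compounds**

F1 | step 12 | (2S,3S)-7,8-bis(benzyloxy)-2-[4-(benzyloxy)phenyl]-4-(benzylsulfanyl)chroman-3-ol, 3,4-trans | c1ccc(cc1)COc1ccc(cc1)[C@@H]1Oc2c(ccc(OCc3ccccc3)c2OCc2ccccc2)[C@H](SCc2ccccc2)[C@H]1O
F2 | step 3 | 3,4-bis(benzyloxy)-6b-[(tert-butyldimethylsilyl)oxy]-1a,6b-dihydro-1H-cyclopropa[b][1]benzofuran (racemic) | CC(C)(C)[Si](C)(C)OC12CC1Oc1c2ccc(OCc2ccccc2)c1OCc1ccccc1
F3 | step 3 | 7,8-bis(benzyloxy)-2-chlorochroman-4-one (racemic) | O=C1CC(Cl)Oc2c1ccc(OCc1ccccc1)c2OCc1ccccc1
F4 | step 6 | (2S,4S)-7,8-bis(benzyloxy)-2-[4-(benzyloxy)phenyl]chroman-4-ol | c1ccc(cc1)COc1ccc(cc1)[C@H]1Oc2c(ccc(OCc3ccccc3)c2OCc2ccccc2)[C@@H](O)C1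
F5 | step 6 | (2S)-7,8-bis(benzyloxy)-2-[4-(benzyloxy)phenyl]-2H-chromene | c1ccc(cc1)COc1ccc(cc1)[C@H]1Oc2c(ccc(OCc3ccccc3)c2OCc2ccccc2)C=C1
F6 | step 6 | (2R,3S,4S)-7,8-bis(benzyloxy)-2-[4-(benzyloxy)phenyl]chroman-3,4-diol (2,3-trans-3,4-cis) | c1ccc(cc1)COc1ccc(cc1)[C@H]1Oc2c(ccc(OCc3ccccc3)c2OCc2ccccc2)[C@H](O)[C@@H]1O
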